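Per second is the unit in which I set the two sides of this flask against each other: D fills the solution with Q, free Z takes Q out, and L handed back to Z holds catalyst as Q.Z.

D 48 mM; Z 0.38 mol%; time 3.0 min

    Q + Z → Q.Z (k1 = 438 M⁻¹ s⁻¹)
    Q.Z ⇌ Z + L (K2 = 0.020 M, k2 = 2.06 s⁻¹)
    D ⇌ Q, rate k3*(cs3 - [Q]) while solid is left; crystals form when [Q] > cs3 (cs3 = 2.2 mM, k3 = 0.0532 s⁻¹)

- north-east: doubling the dissolution coefficient of step 3, all else as stated
- north: doubling the solubility in step 3, all else as stated
- north-west: doubling the amount of Z, all else as stated

1. amount of L at 3.0 min, in percent of the D charged
2. the change that raises the amount of L at 3.0 min, in percent of the D charged most ("none" if none brings more than 2 percentage points) (north-east / north / north-west / none)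
3. amount of L at 3.0 min, in percent of the D charged, after north-west

I carried one quantity, the handover ratio H: uptake constant times free cZ, a pseudo-first-order drain on Q, divided by the dissolution coefficient. With Z as charged, H was 1.50, so dissolution was the slower side, though not by much. In steady flow, L forms at dissolution coefficient times solubility times H over one plus H, which gave me 0.0703 mM s⁻¹ and 26.3 % of D in the time.

Then I turned the settings. Doubling the solubility doubled that flow, to 52.7 %. Doubling the dissolution coefficient halved H and gave 37.6 %. Doubling Z doubled H and gave 32.9 %, less than the dissolution coefficient gave. But L holds Z: counting step-two balance by itself, H reached one at cL of 10.0 mM, or 20.9 % of D. I committed to y below 26.3 %, with north first and north-east second.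

The forecast gave 20.6 %, north as best and 29.4 % after north-west, holding that “doubled Z mainly drains Q against a dissolution limit”. It put north-west at about 29 % and north-east at about 27 %, the reverse of my order for those two.

The flask gave 20.8 %. North added 15 percentage points, north-west 7.1 points and north-east 5.7 points, so north won and north-west beat north-east, with 27.9 % after north-west.

With the run's free Z, H in this flask read 1.02 at 1.50 min, with L at 10.3 %, and 0.859 at 3.00 min. That L stood below the 20.9 % of D at which my reckoning put the crossing. In the neighbour flask, with 190 mM of D at the same loading, H as charged was 5.94, well on the dissolution side, and the same reckoning gave 9.49 %. With free Z at 52.2 %, H in the neighbour flask still read 3.10 at 3.00 min, and that flask gave 8.46 %.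

The rate constants are assumed; the run is a simulation.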